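**Retrosynthetic overview**
- C40 = C15 + C10 + C15: two Wittig olefinations on the C10 dialdehyde 20, first with hydroxy salt 19 (C11=C12, becomes ring A), then with silyl ether salt 18 (C11'=C12', becomes ring B). Salt 19 is made from 18 by desilylation, and the free ring A alcohol is oxidised late with MnO2 to the enone.
- 18 comes from a Julia–Kocienski olefination (C7=C8) of tetrazolyl sulfone 12 with the C5 aldehyde 13.
- C3–OH is set by a ketoreductase on enone 7 (C3 oxygen from allylic oxidation). C6 is set by a Wittig–Still [2,3] shift that transfers chirality from allylic alcohol 2, itself made by CBS reduction of achiral enone 1.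
- No ring is built: both cyclohexene rings are the ring of 1. Ring A (keto ring) enters in the first Wittig step, ring B (hydroxy ring) in the second.

Assumption: the target is the all-E (6S,3'R,6'S) isomer as written, and an R-selective ketoreductase for enone 7 is found by screening a commercial enzyme panel.

Carotenoid numbering is used in the text: C1 gem-dimethyl carbon, C3 oxygenated carbon, C4=C5 ring alkene, C6 side-chain carbon. All polyene steps are run under argon in dim light.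

**Route**

Step 1
Reactants: 1 2,4,4-trimethylcyclohex-2-en-1-one
Product: 2 (R)-2,4,4-trimethylcyclohex-2-en-1-ol
Conditions: (S)-2-methyl-CBS-oxazaborolidine (10 mol %), BH3·SMe2 (0.7 equiv), THF, −20 °C; MeOH, then H2O
Reagents that add atoms: none
Why: Corey–Bakshi–Shibata reduction, in which the catalyst binds the ketone with the 2-methylalkenyl flank as the large group and delivers hydride to one face, setting the carbinol centre as R (about 90–95 % ee expected for an α-substituted cyclohexenone).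

Step 2
Reactants: 2 (R)-2,4,4-trimethylcyclohex-2-en-1-ol
Product: 3 tributyl({[(1R)-2,4,4-trimethylcyclohex-2-en-1-yl]oxy}methyl)stannane
Conditions: KH, Bu3SnCH2I, THF, 0 °C → rt
Reagents that add atoms: tributyl(iodomethyl)stannane CCCC[Sn](CCCC)(CCCC)CI
Why: Williamson etherification of the potassium alkoxide with a primary iodide, which does not touch the carbinol stereocentre.

Step 3
Reactants: 3 tributyl({[(1R)-2,4,4-trimethylcyclohex-2-en-1-yl]oxy}methyl)stannane
Product: 5 [(1S)-2,6,6-trimethylcyclohex-2-en-1-yl]methanol ((S)-α-cyclogeraniol), via lithiomethyl ether 4 (not isolated)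
Conditions: n-BuLi, THF, −78 °C → −20 °C; then H2O
Reagents that add atoms: none
Why: Wittig–Still [2,3]-sigmatropic rearrangement, in which tin–lithium exchange gives the α-alkoxy carbanion that bonds to the far alkene carbon on the face that carried the oxygen, so the R carbinol centre becomes the S centre at C6 and the alkene moves to C4=C5.

Step 4
Reactants: 5 [(1S)-2,6,6-trimethylcyclohex-2-en-1-yl]methanol
Product: 6 [(1S)-2,6,6-trimethylcyclohex-2-en-1-yl]methyl 2,2-dimethylpropanoate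
Conditions: PivCl, pyridine, DMAP (cat.), CH2Cl2, 0 °C → rt
Reagents that add atoms: pivaloyl chloride CC(C)(C)C(Cl)=O
Why: DMAP-catalysed acylation gives a hindered ester that masks the primary alcohol through the oxidation, reduction and silylation that follow.

Step 5
Reactants: 6 [(1S)-2,6,6-trimethylcyclohex-2-en-1-yl]methyl 2,2-dimethylpropanoate
Product: 7 [(1S)-2,6,6-trimethyl-4-oxocyclohex-2-en-1-yl]methyl 2,2-dimethylpropanoate
Conditions: t-BuOOH (70 % aq., 5 equiv), Rh2(cap)4 (dirhodium tetrakis(caprolactamate), 1 mol %), K2CO3 (0.5 equiv), CH2Cl2, rt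
Reagents that add atoms: tert-butyl hydroperoxide CC(C)(C)OO
Why: Radical allylic C–H oxidation (Doyle conditions) goes to the ring CH2 at C3, the only unhindered secondary allylic position, and gives the enone; the shielded tertiary C6–H and its configuration are left alone.

Step 6
Reactants: 7 [(1S)-2,6,6-trimethyl-4-oxocyclohex-2-en-1-yl]methyl 2,2-dimethylpropanoate
Product: 8 [(1S,4R)-4-hydroxy-2,6,6-trimethylcyclohex-2-en-1-yl]methyl 2,2-dimethylpropanoate
Conditions: ketoreductase (R-selective, NADPH-dependent), NADP+ (cat.), i-PrOH (10 % v/v), KH2PO4/K2HPO4 buffer pH 7.0, 30 °C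
Reagents that add atoms: none
Why: The ketoreductase (an NADPH-dependent alcohol dehydrogenase) delivers hydride to one face of the C3 carbonyl under enzyme control and gives the 3R alcohol cis to the C6 substituent; material from the minor 6R enantiomer ends up as unreacted ketone or as the trans diastereomer and is removed on silica.

Step 7
Reactants: 8 [(1S,4R)-4-hydroxy-2,6,6-trimethylcyclohex-2-en-1-yl]methyl 2,2-dimethylpropanoate
Product: 9 [(1S,4R)-4-{[tert-butyl(dimethyl)silyl]oxy}-2,6,6-trimethylcyclohex-2-en-1-yl]methyl 2,2-dimethylpropanoate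
Conditions: TBSCl, imidazole, DMF, rt
Reagents that add atoms: tert-butyldimethylsilyl chloride CC(C)(C)[Si](C)(C)Cl
Why: Imidazole-promoted silylation of the secondary allylic alcohol gives an ether that survives hydride, strong base and methoxide and is later removed with fluoride; no stereocentre is involved.

Step 8
Reactants: 9 [(1S,4R)-4-{[tert-butyl(dimethyl)silyl]oxy}-2,6,6-trimethylcyclohex-2-en-1-yl]methyl 2,2-dimethylpropanoate
Product: 10 [(1S,4R)-4-{[tert-butyl(dimethyl)silyl]oxy}-2,6,6-trimethylcyclohex-2-en-1-yl]methanol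
Conditions: i-Bu2AlH (2.5 equiv), CH2Cl2, −78 °C; aq. KNaC4H4O6
Reagents that add atoms: none
Why: Hydride reduction of the pivalate frees the primary alcohol without touching the silyl ether or the ring alkene.

Step 9
Reactants: 10 [(1S,4R)-4-{[tert-butyl(dimethyl)silyl]oxy}-2,6,6-trimethylcyclohex-2-en-1-yl]methanol
Product: 11 5-({[(1S,4R)-4-{[tert-butyl(dimethyl)silyl]oxy}-2,6,6-trimethylcyclohex-2-en-1-yl]methyl}sulfanyl)-1-phenyl-1H-tetrazole
Conditions: 1-phenyl-1H-tetrazole-5-thiol, PPh3, DIAD, THF, 0 °C → rt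
Reagents that add atoms: 1-phenyl-1H-tetrazole-5-thiol Sc1nnnn1-c1ccccc1
Why: Mitsunobu thioetherification, an SN2 displacement of the activated primary alcohol by the acidic thiol at a CH2 group, so no stereocentre is involved.

Step 10
Reactants: 11 5-({[(1S,4R)-4-{[tert-butyl(dimethyl)silyl]oxy}-2,6,6-trimethylcyclohex-2-en-1-yl]methyl}sulfanyl)-1-phenyl-1H-tetrazole
Product: 12 5-({[(1S,4R)-4-{[tert-butyl(dimethyl)silyl]oxy}-2,6,6-trimethylcyclohex-2-en-1-yl]methyl}sulfonyl)-1-phenyl-1H-tetrazole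
Conditions: H2O2 (30 % aq.), (NH4)6Mo7O24·4H2O (10 mol %), EtOH, 0 °C → rt
Reagents that add atoms: hydrogen peroxide OO
Why: Molybdate-catalysed peroxide oxidation takes the sulfide to the sulfone while leaving the unactivated trisubstituted ring alkene and the silyl ether intact.

Step 11
Reactants: 12 5-({[(1S,4R)-4-{[tert-butyl(dimethyl)silyl]oxy}-2,6,6-trimethylcyclohex-2-en-1-yl]methyl}sulfonyl)-1-phenyl-1H-tetrazole; 13 (2E)-3-formylbut-2-en-1-yl acetate ((E)-4-acetoxy-2-methylbut-2-enal)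
Product: 15 (2E,4E)-5-[(1S,4R)-4-{[tert-butyl(dimethyl)silyl]oxy}-2,6,6-trimethylcyclohex-2-en-1-yl]-3-methylpenta-2,4-dien-1-yl acetate, via potassium sulfonyl carbanion 14 (not isolated)
Conditions: KN(SiMe3)2 (1.1 equiv), DME, −60 °C, 30 min; then 13, −60 °C → rt; H2O
Reagents that add atoms: none
Why: Julia–Kocienski olefination, in which the metalated tetrazolyl sulfone adds to the enal and Smiles rearrangement with loss of SO2 and tetrazololate gives the 7E alkene; the 9E geometry comes unchanged from 13 and the ring stereocentres lie outside the reacting atoms.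

Step 12
Reactants: 15 (2E,4E)-5-[(1S,4R)-4-{[tert-butyl(dimethyl)silyl]oxy}-2,6,6-trimethylcyclohex-2-en-1-yl]-3-methylpenta-2,4-dien-1-yl acetate
Product: 16 (2E,4E)-5-[(1S,4R)-4-{[tert-butyl(dimethyl)silyl]oxy}-2,6,6-trimethylcyclohex-2-en-1-yl]-3-methylpenta-2,4-dien-1-ol
Conditions: K2CO3 (cat.), MeOH, 0 °C → rt
Reagents that add atoms: none
Why: Base-catalysed transesterification removes the primary allylic acetate while the secondary silyl ether is inert.

Step 13
Reactants: 16 (2E,4E)-5-[(1S,4R)-4-{[tert-butyl(dimethyl)silyl]oxy}-2,6,6-trimethylcyclohex-2-en-1-yl]-3-methylpenta-2,4-dien-1-ol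
Product: 18 [(2E,4E)-5-[(1S,4R)-4-{[tert-butyl(dimethyl)silyl]oxy}-2,6,6-trimethylcyclohex-2-en-1-yl]-3-methylpenta-2,4-dien-1-yl]triphenylphosphonium bromide, via allylic bromide 17 (not isolated)
Conditions: CBr4, PPh3, CH2Cl2, −10 °C; short silica plug; then PPh3, EtOAc, rt (salt precipitates)
Reagents that add atoms: carbon tetrabromide BrC(Br)(Br)Br; triphenylphosphine c1ccccc1P(c1ccccc1)c1ccccc1
Why: Appel bromination of the primary dienylic alcohol under neutral conditions followed by SN2 quaternisation of PPh3 gives the C15 Wittig salt without ionising the ring allylic silyl ether.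

Step 14
Reactants: 18 [(2E,4E)-5-[(1S,4R)-4-{[tert-butyl(dimethyl)silyl]oxy}-2,6,6-trimethylcyclohex-2-en-1-yl]-3-methylpenta-2,4-dien-1-yl]triphenylphosphonium bromide (about 45 % of the batch; the rest is kept for step 16)
Product: 19 [(2E,4E)-5-[(1S,4R)-4-hydroxy-2,6,6-trimethylcyclohex-2-en-1-yl]-3-methylpenta-2,4-dien-1-yl]triphenylphosphonium bromide
Conditions: HF·pyridine, pyridine, THF, 0 °C → rt; CH2Cl2 extraction from aq. NaBr; precipitation from EtOAc
Reagents that add atoms: none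
Why: Pyridine-buffered HF cleaves the Si–O bond without forming the ylide or ionising the ring allylic alcohol, and gives the hydroxy Wittig salt whose free OH marks the future ring A; the bromide counter-ion is kept by the NaBr wash.

Step 15
Reactants: 19 [(2E,4E)-5-[(1S,4R)-4-hydroxy-2,6,6-trimethylcyclohex-2-en-1-yl]-3-methylpenta-2,4-dien-1-yl]triphenylphosphonium bromide; 20 (2E,4E,6E)-2,7-dimethylocta-2,4,6-trienedial
Product: 22 (3R,6S)-3-hydroxy-12'-apo-ε-caroten-12'-al (all-E C25 aldehyde), via hydroxy phosphorus ylide 21 (not isolated)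
Conditions: 20 (3 equiv), NaOMe (1.1 equiv), CH2Cl2/MeOH, 0 °C → rt (19 added slowly); then n-heptane/EtOAc, reflux
Reagents that add atoms: none
Why: Wittig olefination of one aldehyde group of the excess dialdehyde by the semi-stabilised ylide, which tolerates the free hydroxyl, forms C11=C12, and the hindered 11Z isomer formed alongside is equilibrated thermally to the all-E aldehyde.

Step 16
Reactants: 22 (3R,6S)-3-hydroxy-12'-apo-ε-caroten-12'-al; 18 [(2E,4E)-5-[(1S,4R)-4-{[tert-butyl(dimethyl)silyl]oxy}-2,6,6-trimethylcyclohex-2-en-1-yl]-3-methylpenta-2,4-dien-1-yl]triphenylphosphonium bromide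
Product: 24 (3R,6S,3'R,6'S)-3'-{[tert-butyl(dimethyl)silyl]oxy}-ε,ε-caroten-3-ol, via silyloxy phosphorus ylide 23 (not isolated)
Conditions: 18 (1.3 equiv), NaOMe, CH2Cl2/MeOH, 0 °C → rt; then n-heptane, reflux
Reagents that add atoms: none
Why: A second Wittig olefination (C11'=C12') with the silyl-protected ylide completes the C40 chain with ring A free and ring B silylated, again followed by thermal Z-to-E equilibration.

Step 17
Reactants: 24 (3R,6S,3'R,6'S)-3'-{[tert-butyl(dimethyl)silyl]oxy}-ε,ε-caroten-3-ol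
Product: 25 (6S,3'R,6'S)-3'-{[tert-butyl(dimethyl)silyl]oxy}-ε,ε-caroten-3-one
Conditions: MnO2 (activated, 20 equiv), CH2Cl2, rt, dark
Reagents that add atoms: none
Why: MnO2 oxidises only the free allylic alcohol of ring A to the conjugated enone under neutral heterogeneous conditions, so the base-sensitive C6 centre γ to the new ketone and the silyl ether of ring B are preserved.

Step 18
Reactants: 25 (6S,3'R,6'S)-3'-{[tert-butyl(dimethyl)silyl]oxy}-ε,ε-caroten-3-one
Product: 26 (6S,3'R,6'S)-3'-hydroxy-ε,ε-caroten-3-one (all-E)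
Conditions: HF·pyridine, pyridine, THF, 0 °C → rt
Reagents that add atoms: none
Why: Buffered fluoride desilylation under non-basic conditions releases the 3'R allylic alcohol of ring B without epimerising C6 of the enone ring or disturbing the polyene.

**Compound list**

1 | 2,4,4-trimethylcyclohex-2-en-1-one | CC1=CC(C)(C)CCC1=O | starting material
2 | (R)-2,4,4-trimethylcyclohex-2-en-1-ol | CC1=CC(C)(C)CC[C@H]1O | intermediate
3 | tributyl({[(1R)-2,4,4-trimethylcyclohex-2-en-1-yl]oxy}methyl)stannane | CC1=CC(C)(C)CC[C@H]1OC[Sn](CCCC)(CCCC)CCCC | intermediate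
4 | {[(1R)-2,4,4-trimethylcyclohex-2-en-1-yl]oxy}methyllithium | CC1=CC(C)(C)CC[C@H]1OC[Li] | intermediate
5 | [(1S)-2,6,6-trimethylcyclohex-2-en-1-yl]methanol | OC[C@@H]1C(C)=CCCC1(C)C | intermediate
6 | [(1S)-2,6,6-trimethylcyclohex-2-en-1-yl]methyl 2,2-dimethylpropanoate | CC(C)(C)C(=O)OC[C@@H]1C(C)=CCCC1(C)C | intermediate
7 | [(1S)-2,6,6-trimethyl-4-oxocyclohex-2-en-1-yl]methyl 2,2-dimethylpropanoate | CC(C)(C)C(=O)OC[C@@H]1C(C)=CC(=O)CC1(C)C | intermediate
8 | [(1S,4R)-4-hydroxy-2,6,6-trimethylcyclohex-2-en-1-yl]methyl 2,2-dimethylpropanoate | CC(C)(C)C(=O)OC[C@@H]1C(C)=C[C@H](O)CC1(C)C | intermediate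
9 | [(1S,4R)-4-{[tert-butyl(dimethyl)silyl]oxy}-2,6,6-trimethylcyclohex-2-en-1-yl]methyl 2,2-dimethylpropanoate | CC(C)(C)C(=O)OC[C@@H]1C(C)=C[C@H](O[Si](C)(C)C(C)(C)C)CC1(C)C | intermediate
10 | [(1S,4R)-4-{[tert-butyl(dimethyl)silyl]oxy}-2,6,6-trimethylcyclohex-2-en-1-yl]methanol | OC[C@@H]1C(C)=C[C@H](O[Si](C)(C)C(C)(C)C)CC1(C)C | intermediate
11 | 5-({[(1S,4R)-4-{[tert-butyl(dimethyl)silyl]oxy}-2,6,6-trimethylcyclohex-2-en-1-yl]methyl}sulfanyl)-1-phenyl-1H-tetrazole | c1ccccc1-n1nnnc1SC[C@@H]1C(C)=C[C@H](O[Si](C)(C)C(C)(C)C)CC1(C)C | intermediate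
12 | 5-({[(1S,4R)-4-{[tert-butyl(dimethyl)silyl]oxy}-2,6,6-trimethylcyclohex-2-en-1-yl]methyl}sulfonyl)-1-phenyl-1H-tetrazole | c1ccccc1-n1nnnc1S(=O)(=O)C[C@@H]1C(C)=C[C@H](O[Si](C)(C)C(C)(C)C)CC1(C)C | intermediate
13 | (2E)-3-formylbut-2-en-1-yl acetate | CC(=O)OC/C=C(C)/C=O | starting material
14 | potassium salt of the α-sulfonyl carbanion of 12 | [K+].c1ccccc1-n1nnnc1S(=O)(=O)[CH-][C@@H]1C(C)=C[C@H](O[Si](C)(C)C(C)(C)C)CC1(C)C | intermediate
15 | (2E,4E)-5-[(1S,4R)-4-{[tert-butyl(dimethyl)silyl]oxy}-2,6,6-trimethylcyclohex-2-en-1-yl]-3-methylpenta-2,4-dien-1-yl acetate | CC(=O)OC/C=C(C)/C=C/[C@@H]1C(C)=C[C@H](O[Si](C)(C)C(C)(C)C)CC1(C)C | intermediate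
16 | (2E,4E)-5-[(1S,4R)-4-{[tert-butyl(dimethyl)silyl]oxy}-2,6,6-trimethylcyclohex-2-en-1-yl]-3-methylpenta-2,4-dien-1-ol | OC/C=C(C)/C=C/[C@@H]1C(C)=C[C@H](O[Si](C)(C)C(C)(C)C)CC1(C)C | intermediate
17 | (2E,4E)-5-[(1S,4R)-4-{[tert-butyl(dimethyl)silyl]oxy}-2,6,6-trimethylcyclohex-2-en-1-yl]-3-methylpenta-2,4-dien-1-yl bromide | BrC/C=C(C)/C=C/[C@@H]1C(C)=C[C@H](O[Si](C)(C)C(C)(C)C)CC1(C)C | intermediate
18 | [(2E,4E)-5-[(1S,4R)-4-{[tert-butyl(dimethyl)silyl]oxy}-2,6,6-trimethylcyclohex-2-en-1-yl]-3-methylpenta-2,4-dien-1-yl]triphenylphosphonium bromide | [Br-].c1ccccc1[P+](c1ccccc1)(c1ccccc1)C/C=C(C)/C=C/[C@@H]1C(C)=C[C@H](O[Si](C)(C)C(C)(C)C)CC1(C)C | intermediate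
19 | [(2E,4E)-5-[(1S,4R)-4-hydroxy-2,6,6-trimethylcyclohex-2-en-1-yl]-3-methylpenta-2,4-dien-1-yl]triphenylphosphonium bromide | [Br-].c1ccccc1[P+](c1ccccc1)(c1ccccc1)C/C=C(C)/C=C/[C@@H]1C(C)=C[C@H](O)CC1(C)C | intermediate
20 | (2E,4E,6E)-2,7-dimethylocta-2,4,6-trienedial | O=C/C(C)=C/C=C/C=C(C)/C=O | starting material
21 | triphenylphosphonium ylide of 19 | c1ccccc1[P+](c1ccccc1)(c1ccccc1)[CH-]/C=C(C)/C=C/[C@@H]1C(C)=C[C@H](O)CC1(C)C | intermediate
22 | (3R,6S)-3-hydroxy-12'-apo-ε-caroten-12'-al | O=C/C(C)=C/C=C/C=C(C)/C=C/C=C(C)/C=C/[C@@H]1C(C)=C[C@H](O)CC1(C)C | intermediate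
23 | triphenylphosphonium ylide of 18 | c1ccccc1[P+](c1ccccc1)(c1ccccc1)[CH-]/C=C(C)/C=C/[C@@H]1C(C)=C[C@H](O[Si](C)(C)C(C)(C)C)CC1(C)C | intermediate
24 | (3R,6S,3'R,6'S)-3'-{[tert-butyl(dimethyl)silyl]oxy}-ε,ε-caroten-3-ol | CC1=C[C@H](O)CC(C)(C)[C@@H]1/C=C/C(C)=C/C=C/C(C)=C/C=C/C=C(C)/C=C/C=C(C)/C=C/[C@@H]1C(C)=C[C@H](O[Si](C)(C)C(C)(C)C)CC1(C)C | intermediate
25 | (6S,3'R,6'S)-3'-{[tert-butyl(dimethyl)silyl]oxy}-ε,ε-caroten-3-one | CC1=CC(=O)CC(C)(C)[C@@H]1/C=C/C(C)=C/C=C/C(C)=C/C=C/C=C(C)/C=C/C=C(C)/C=C/[C@@H]1C(C)=C[C@H](O[Si](C)(C)C(C)(C)C)CC1(C)C | intermediate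
26 | (6S,3'R,6'S)-3'-hydroxy-ε,ε-caroten-3-one | CC1=CC(=O)CC(C)(C)[C@@H]1/C=C/C(C)=C/C=C/C(C)=C/C=C/C=C(C)/C=C/C=C(C)/C=C/[C@@H]1C(C)=C[C@H](O)CC1(C)C | target

**Step count and risks**

Total step count: 18. Longest linear sequence: 18 steps (1 → 26). Salt 18 feeds both step 14 and step 16, so the only side branch is the direct use of 18 in step 16.

The three steps most likely to fail:

Step 3 (Wittig–Still shift onto a carbon next to a quaternary centre; a [1,2]-shift or simple destannylation could compete). The fallback sets out from 2 and returns at 5. Alcohol 2 is heated with N,N-dimethylformamide dimethyl acetal (xylene, 160 °C, sealed tube); the Büchi carbene [2,3] rearrangement follows the same suprafacial course and gives (1S)-N,N,2,6,6-pentamethylcyclohex-2-ene-1-carboxamide F1. Partial reduction with Cp2Zr(H)Cl (THF, rt) gives (1S)-2,6,6-trimethylcyclohex-2-ene-1-carbaldehyde F2, which is reduced at once with NaBH4 (MeOH, 0 °C) to 5.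

Step 6 (no ketoreductase of the panel may accept 7, or the 3R alcohol may not form cleanly). The fallback sets out from 7 and returns at 8. Luche reduction (NaBH4, CeCl3·7H2O, MeOH, −78 °C) gives 8 mixed with its C3 epimer [(1S,4S)-4-hydroxy-2,6,6-trimethylcyclohex-2-en-1-yl]methyl 2,2-dimethylpropanoate F3. A lipase (triacylglycerol hydrolase from Burkholderia cepacia, vinyl acetate, t-BuOMe, 30 °C) then acetylates only one epimer. By the Kazlauskas size rule this should be the 3S alcohol, giving [(1S,4S)-4-acetoxy-2,6,6-trimethylcyclohex-2-en-1-yl]methyl 2,2-dimethylpropanoate F4; the direction of this preference is a prediction, not a checked fact. Unreacted 8 is separated from F4 on silica and goes on to step 7. F4 is recycled by K2CO3/MeOH back to F3 and by MnO2 oxidation back to 7.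

Step 11 (Julia–Kocienski coupling of a hindered sulfone with a base-sensitive acetoxy enal; low conversion or poor 7E/7Z ratio). The fallback sets out from 10 and returns at 16, with the ring now as the electrophile. Dess–Martin periodinane (NaHCO3, CH2Cl2, 0 °C) oxidises 10 to (1S,4R)-4-{[tert-butyl(dimethyl)silyl]oxy}-2,6,6-trimethylcyclohex-2-ene-1-carbaldehyde F5. This is used at once in a Horner–Wadsworth–Emmons reaction with triethyl 3-methyl-4-phosphonocrotonate (LiN(SiMe3)2, THF, −78 → 0 °C) to give ethyl (2E,4E)-5-[(1S,4R)-4-{[tert-butyl(dimethyl)silyl]oxy}-2,6,6-trimethylcyclohex-2-en-1-yl]-3-methylpenta-2,4-dienoate F6. Reduction with i-Bu2AlH (CH2Cl2, −78 °C) gives 16.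

**Further compounds**

F1 | step 3 | (1S)-N,N,2,6,6-pentamethylcyclohex-2-ene-1-carboxamide | CN(C)C(=O)[C@@H]1C(C)=CCCC1(C)C
F2 | step 3 | (1S)-2,6,6-trimethylcyclohex-2-ene-1-carbaldehyde | O=C[C@@H]1C(C)=CCCC1(C)C
F3 | step 6 | [(1S,4S)-4-hydroxy-2,6,6-trimethylcyclohex-2-en-1-yl]methyl 2,2-dimethylpropanoate | CC(C)(C)C(=O)OC[C@@H]1C(C)=C[C@@H](O)CC1(C)C
F4 | step 6 | [(1S,4S)-4-acetoxy-2,6,6-trimethylcyclohex-2-en-1-yl]methyl 2,2-dimethylpropanoate | CC(C)(C)C(=O)OC[C@@H]1C(C)=C[C@@H](OC(C)=O)CC1(C)C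
F5 | step 11 | (1S,4R)-4-{[tert-butyl(dimethyl)silyl]oxy}-2,6,6-trimethylcyclohex-2-ene-1-carbaldehyde | O=C[C@@H]1C(C)=C[C@H](O[Si](C)(C)C(C)(C)C)CC1(C)C
F6 | step 11 | ethyl (2E,4E)-5-[(1S,4R)-4-{[tert-butyl(dimethyl)silyl]oxy}-2,6,6-trimethylcyclohex-2-en-1-yl]-3-methylpenta-2,4-dienoate | CCOC(=O)/C=C(C)/C=C/[C@@H]1C(C)=C[C@H](O[Si](C)(C)C(C)(C)C)CC1(C)C
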